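## Structural features

The target is a coumestan: benzene ring A, lactone (α-pyranone) ring B, furan ring C and phenolic benzene ring D, fused into a flat 6H-benzofuro[3,2-c]chromen-6-one. Coumarin numbers are used here for rings A and B (O1, C2 carbonyl, C3, C4, C4a to C8a) and primed numbers for ring D; ring C consists of C3, C4, the furan oxygen, C2' and C1'. Ring A is substituted everywhere except C8: C7 carries the methoxy group, and a 2,2-dimethyldihydropyran (ring E) is fused across C5–C6 with its oxygen on C5, peri to C4 and the furan oxygen. The molecule has no stereocentre and is achiral, so every selectivity question is one of regiochemistry or chemoselectivity. Sensitive groups are the lactone (hydroxide and strong nucleophiles), the free phenol at C4' (oxidants), the methyl ether and tertiary alkyl aryl ether (strong Lewis acids, so late dealkylation tactics are excluded) and the benzylic CH2 of ring E (quinone oxidants). The real difficulty is twofold: the order of three different oxygen substituents and one carbon substituent around ring A, and joining ring D through both C3–C1' and O–C2' with its hydroxyl para to C1' rather than para to C2'. The key step uses the 1,3-relationship of the ring-D oxygens at C2' and C4': these are the two carbonyl carbons of a cyclohexane-1,3-dione, and C1' is the α-carbon flanked by only one of them. A 6-halogenated 3-alkoxycyclohexenone therefore carries the ring-D pattern at one oxidation level below the arene.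

## Logic of the disconnections

12 ⇒ 11. No skeletal bond is cut; ring D is taken back to its furan-fused cyclohexanone (C3'H2, C4'=O, C5'H2, C6'H2). Ring D thereby becomes a carbonyl compound that can be built by enolate chemistry, and the phenol needs no protecting group. The forward step must remove one molecule of H2 from ring D only, sparing the CH2–CH2 unit of ring E and the phenol it creates.

11 ⇒ 6 + 9. The bonds C3–C1' and O(furan)–C2' are cut, which opens ring C. C3 of 6 is a stabilised carbon nucleophile, C1' of 9 is electrophilic as a CHBr carbon, and C2' is a carbonyl that can take up the 4-hydroxyl. This is the convergent cut: it separates the complete A/B/E unit from a six-carbon ring-D unit. The forward step needs C- rather than O-alkylation, closure through the 4-hydroxyl, hydrolysis of the enol ether, and a base mild enough that 9 does not lose HBr.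

6 ⇒ 4 + 5. The bonds O1–C2 and C2–C3 of ring B are cut, so that C2 arrives as a one-carbon unit already at the lactone oxidation level. In 4 the acetyl group stands between the ring-E oxygen and the single free phenol, so ring B can close in one sense only. The forward step asks for enolate acylation and lactonisation under strong base without harm to ring E.

4 ⇒ 3 ⇒ 1 + 2. A C3=C4 double bond is reintroduced in ring E, and the resulting chromene is cut at the aryl–CH bond and the O–CMe2 bond. The two phenols of 1 are equivalent by symmetry, so only one mono-annulation product can form, and the methoxy group blocks closure on the other side. The forward steps must stop at mono-annulation and must hydrogenate the styrene-type double bond without reducing the aryl ketone.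

9 ⇒ 7. The C–Br bond is cut back to the kinetic α'-enolate of the vinylogous ester. The forward step must functionalise C6 rather than C2 or C4 and must stop at mono-bromination.

## Other disconnections considered

Alternative 1: Ring B is cut at C4–C4a and O1–C2, giving phloroglucinol A1 as ring A and the coumaranone ester A2 (ethyl 6-benzyloxy-2-oxo-2,3-dihydrobenzofuran-3-carboxylate) as ring D plus the C2–C3–C4 unit. Heating both in diphenyl ether should C-acylate A1 with one malonyl carbonyl and lactonise with the other, opening the coumaranone and giving the 3-aryl-4,5,7-trihydroxycoumarin A3.
- In favour: the step is convergent, the symmetry of A1 removes any regiochemical question in the acylation, and ring D arrives aromatic with its oxygen fixed by the starting material. On that last point it is better than the chosen plan, which needs a late oxidation.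
- Against: after furan closure to the 1,3-dihydroxycoumestan A4, ring A has still to be built up. C-prenylation must pick the position between the two hydroxyls, and the pyran must close on the peri hydroxyl rather than the other one. Neither choice is controlled by the structure. Methylation and debenzylation follow.
- Comparison: the mechanism of the key step is simple and thermal, but it needs about 250 °C, and A2 is itself a multistep compound. The count comes to seven or more steps with two poorly controlled ones, against six steps in which the ring-A pattern is set in the first step by the symmetry of 1.

Alternative 2: The bonds O–C4, C3–C2 and C2–O1 are cut, giving the bis(ortho-hydroxyaryl)alkyne A5 and carbon monoxide as the source of C2. With PdI2 and thiourea (divalent palladium), CO, Cs2CO3 and CBr4 as reoxidant, the ring-D phenol should add to the alkyne carbon on ring A, CO should insert, and the ring-A phenol should trap the acylpalladium to give the ring-D benzyl ether A6.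
- In favour: three bonds and two rings form in one operation at the final oxidation level, and only a hydrogenolysis remains. In bonds formed per step and in mildness of the last step it is better than the chosen plan.
- Against: the two phenols must take different roles. If the ring-A phenol performs the oxypalladation, the constitutional isomer A7 results, with lactone and furan exchanged between rings A and D. Only a modest electronic bias from the richer ring A favours the desired sense. A5 also needs two Sonogashira couplings, one onto a tetrasubstituted electron-rich ring-A iodide, and free ortho-alkynylphenols tend to cyclise early, so protecting groups would be needed.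
- Comparison: the chosen plan fixes the sense of annulation by ring size rather than by relative phenol reactivity, avoids CO and CBr4, and is shorter (six steps against roughly nine or ten).

Alternative 3: The bonds C3–C1' and O1–C2 are cut at the isoflavone level. The chalcone A9 would come from 4 and 2,4-bis(benzyloxy)benzaldehyde A8 by Claisen–Schmidt condensation. Tl(NO3)3 (trivalent thallium) in methanol with trimethyl orthoformate should shift ring D from the β- to the α-carbon, and HCl should then close the ring-A phenol onto the acetal carbon to give the isoflavone A10.
- In favour: it shares 4 with the chosen route, the dialkoxyphenyl ring is a very good migrating group, and the ring-D oxygen pattern is fixed by A8. On regiocontrol of ring D it is the equal of the chosen plan.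
- Against: A10 is at the wrong oxidation level. C2 is a CH that must become the lactone carbonyl, and the 2'-oxygen is not yet bonded to C4. That means debenzylation, hydride reduction with ring closure to the dihydro skeleton, and quinone oxidations back up to the coumestan. These oxidations are harsher than the single dehydrogenation of the chosen plan and would act in the presence of the ring-E benzylic CH2 and a free phenol.
- Comparison: stoichiometric thallium is a handling burden, and the total is about nine steps against six. The chosen plan brings C2 in at the lactone level from 5 and never has to change it.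

Key step: step 5

Assumption: 9 is used as the freshly prepared racemate; its stereocentre becomes the sp2 carbon C1' in step 5. Ring D of 11 is a furan-fused (β,γ-unsaturated) cyclohexanone, so step 6 removes one molecule of H2.

## Route

Step 1
Reactants: 1 2,6-dihydroxy-4-methoxyacetophenone; 2 3-methylbut-2-enal (prenal)
Product: 3 8-acetyl-7-hydroxy-5-methoxy-2,2-dimethyl-2H-chromene
Conditions: 2 (1.1 equiv), ethylenediammonium diacetate (10 mol %), toluene, reflux
Reagents that add atoms: none
Why: Formal [3+3] chromenylation: Knoevenagel-type condensation at the ring carbon between OH and OMe, then oxa-6π electrocyclisation of the dienone; the two phenols of 1 are equivalent and the methoxy group blocks the other side, so one mono-chromene is expected.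

Step 2
Reactants: 3 8-acetyl-7-hydroxy-5-methoxy-2,2-dimethyl-2H-chromene
Product: 4 8-acetyl-7-hydroxy-5-methoxy-2,2-dimethylchroman
Conditions: H2 (1 atm), Pd/C (10 wt %), EtOAc, rt
Reagents that add atoms: none
Why: Catalytic hydrogenation of the styrene-type C3=C4 bond; the hydrogen-bonded, di-ortho-substituted aryl ketone and the aryl ethers should survive at 1 atm and room temperature.

Step 3
Reactants: 4 8-acetyl-7-hydroxy-5-methoxy-2,2-dimethylchroman; 5 diethyl carbonate
Product: 6 4-hydroxy-7-methoxycoumarin with a 2,2-dimethyl-3,4-dihydro-2H-pyran fused at C5–C6 (ring oxygen on C5)
Conditions: NaH (3.5 equiv), 5 (5 equiv), toluene, 110 °C; then cold aq. HCl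
Reagents that add atoms: none
Why: Standard 4-hydroxycoumarin synthesis from an ortho-hydroxyacetophenone: Claisen-type ethoxycarbonylation by the carbonate and ring closure with the single neighbouring phenoxide; the product rests as its stabilised sodium salt until acidification.

Step 4
Reactants: 7 3-ethoxycyclohex-2-en-1-one
Product: 9 6-bromo-3-ethoxycyclohex-2-en-1-one (racemic), via lithium dienolate 8 (not isolated)
Conditions: LiN(iPr)2 (LDA, 1.05 equiv), THF, −78 °C; then NBS (1.05 equiv), −78 °C; aq. NH4Cl
Reagents that add atoms: N-bromosuccinimide, O=C1CCC(=O)N1Br
Why: Kinetic α'-deprotonation of the vinylogous ester (the enolate used in Stork–Danheiser alkylations) and electrophilic bromination at that carbon; the new stereocentre is racemic and is destroyed in step 5.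

Step 5
Reactants: 6 4-hydroxy-7-methoxycoumarin with the C5–C6 fused dimethyldihydropyran; 9 6-bromo-3-ethoxycyclohex-2-en-1-one (racemic)
Product: 11 ring-D ketone of the target (ring D as a cyclohexanone fused to the furan through C1'=C2': C3'H2 then C4'=O then C5'H2 then C6'H2), via C3-alkylated coumarin 10 (not isolated)
Conditions: KHCO3 (1.0 equiv), 1,4-dioxane–H2O 1:1, 40 °C; then TsOH·H2O (1.0 equiv), 90 °C, Ar
Reagents that add atoms: water, O
Why: Bicarbonate converts 6, a vinylogous carboxylic acid, into its potassium salt, whose soft C3 carbon should displace bromide from the CHBr carbon of 9 by SN2 to give 10; aldol-type attack on the carbonyl of 9 is not expected because a vinylogous ester carbonyl is a poor electrophile for a stabilised anion. After acidification the 4-hydroxyl adds to the neighbouring ring carbonyl of 10 (activated as its protonated, oxygen-stabilised allyl cation) in a 5-exo-trig closure, water is lost to give the aromatic furan ring C, and the remaining enol ether is hydrolysed by the water of the medium to the C4' ketone. The closest known reaction type is the C-alkylation and cyclodehydration of 4-hydroxycoumarins and cyclic 1,3-diones with cyclic α-halo ketones (a Feist–Benary-type furan annulation with Paal–Knorr-like closure), which gives tetrahydrocoumestans. No stereocentre is created in the product, since the CH centre of 10 becomes the sp2 carbon C1'. Three selectivities are needed: C- over O-alkylation, favoured by the hydrogen-bonding aqueous medium and the soft secondary bromide; closure through the enolic 4-hydroxyl rather than the lactone carbonyl oxygen, favoured because the hydroxyl is the better nucleophile and the coumarin form is retained; and the sense of annulation, fixed by ring size, since only the carbonyl next to the new C3–C1' bond can be reached through a five-membered ring while closure onto the ethoxy-bearing carbon would need a seven-membered one. That last point places the second ring-D oxygen at C4', para to C1'. The order of furan closure and enol ether hydrolysis does not matter, as both sequences converge on 11.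

Step 6
Reactants: 11 ring-D ketone of the target
Product: 12 target: 9-hydroxy-3-methoxycoumestan with a 2,2-dimethyl-3,4-dihydro-2H-pyran fused at C1–C2 (oxygen on C1); in the numbering used here 4'-OH, 7-OMe, ring E on C5–C6
Conditions: DDQ (1.1 equiv), 1,4-dioxane, rt, Ar
Reagents that add atoms: none
Why: DDQ dehydrogenation: 11 equilibrates with its furan-conjugated enol, a 1,3-cyclohexadiene that loses hydride from C5'/C6' and then a proton to give the phenol; the benzylic CH2 of ring E should react far more slowly at room temperature with one equivalent of oxidant.

## Compound list

1 | 2,6-dihydroxy-4-methoxyacetophenone | CC(=O)c1c(O)cc(OC)cc1O | starting material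
2 | 3-methylbut-2-enal (prenal) | CC(C)=CC=O | starting material
3 | 8-acetyl-7-hydroxy-5-methoxy-2,2-dimethyl-2H-chromene | CC(=O)c1c(O)cc(OC)c2C=CC(C)(C)Oc12 | intermediate
4 | 8-acetyl-7-hydroxy-5-methoxy-2,2-dimethylchroman | CC(=O)c1c(O)cc(OC)c2CCC(C)(C)Oc12 | intermediate
5 | diethyl carbonate | CCOC(=O)OCC | starting material
6 | 4-hydroxy-7-methoxycoumarin with a 2,2-dimethyl-3,4-dihydro-2H-pyran fused at C5–C6 (oxygen on C5) | COc1cc2oc(=O)cc(O)c2c2c1CCC(C)(C)O2 | intermediate
7 | 3-ethoxycyclohex-2-en-1-one | CCOC1=CC(=O)CCC1 | starting material
8 | lithium 5-ethoxycyclohexa-1,5-dien-1-olate (kinetic α'-enolate of 7) | [Li+].[O-]C1=CCCC(OCC)=C1 | intermediate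
9 | 6-bromo-3-ethoxycyclohex-2-en-1-one (racemic) | CCOC1=CC(=O)C(Br)CC1 | intermediate
10 | 6 carrying a 4-ethoxy-2-oxocyclohex-3-en-1-yl group on C3 (racemic) | COc1cc2oc(=O)c(C3CCC(OCC)=CC3=O)c(O)c2c2c1CCC(C)(C)O2 | intermediate
11 | ring-D ketone of the target (C4'=O; C3', C5', C6' as CH2) | COc1cc2oc(=O)c3c4CCC(=O)Cc4oc3c2c2c1CCC(C)(C)O2 | intermediate
12 | 9-hydroxy-3-methoxycoumestan with a 2,2-dimethyl-3,4-dihydro-2H-pyran fused at C1–C2 (oxygen on C1) | COc1cc2oc(=O)c3c4ccc(O)cc4oc3c2c2c1CCC(C)(C)O2 | target

## Step count and least certain steps

Total: 6 steps. Longest linear sequence: 5 steps (steps 1, 2, 3, 5 and 6); step 4 is a one-step side branch.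

Step 5 (key step).
- Risk: alkylation of the ambident coumarin anion on oxygen instead of C3 is the most likely failure. Loss of HBr from 9 with aromatisation before it is captured, and closure through the lactone oxygen in the acid stage, are further risks. All three stem from the modest SN2 reactivity of a secondary α-bromo vinylogous ester.
- Fallback, setting out from 6 and returning at 12 (it replaces steps 5 and 6): ring D is brought in aromatic. POCl3 with BnEt3NCl in MeCN converts 6 into the 4-chlorocoumarin F1. 3-Benzyloxyphenol with K2CO3 in DMF at 80 °C gives, by addition–elimination at C4, the 4-(3-benzyloxyphenoxy)coumarin F2. Pd(OAc)2 (catalytic) with AgOAc in pivalic acid at 110 °C performs the known intramolecular dehydrogenative coupling of C3–H with the aryl C–H para to the benzyloxy group, the less hindered of the two ortho positions, to give the ring-D benzyl ether F3. Hydrogenolysis (H2, Pd/C, EtOAc) then gives 12.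

Step 4.
- Risk: proton transfer between the bromo ketone formed and unreacted enolate, leading to double bromination and recovered 7; bromination at C2; loss of HBr on work-up or storage.
- Fallback, setting out from 7 and returning at 9: the kinetic enolate is trapped with Me3SiCl and the 2-trimethylsilyloxy-4-ethoxycyclohexa-1,3-diene F4 is isolated. It is then brominated with NBS in THF at 0 °C under neutral conditions, where no enolate is present to exchange protons.

Step 6.
- Risk: over-oxidation, either by hydride abstraction from the benzylic CH2 of ring E (dehydrogenation of ring E) or by attack of the quinone on the electron-rich phenol once formed.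
- Fallback, setting out from 11 and returning at 12: halogenation and elimination replace hydride abstraction. PhNMe3Br3 in THF at 0 °C brominates the activated CH2 between furan and ketone to give the 3'-bromo ketone F5. Li2CO3 and LiBr in DMF at 100 °C then remove HBr through the enol, as α-bromo-2-tetralones go to 2-naphthols.

Step 1.
- Risk: a second annulation on the remaining, equally placed phenol, or slow condensation because the acetyl group deactivates the ring.
- Fallback, setting out from 1 and returning at 4 (step 2 is then not needed): Friedel–Crafts prenylation with 2-methylbut-3-en-2-ol and BF3·OEt2 in dioxane gives the C-prenyl acetophenone F6. TsOH in toluene at 80 °C closes the only adjacent hydroxyl onto the prenyl double bond to give the chroman directly.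

## Further compounds

F1 | step 5 | 4-chloro analogue of 6 (4-chloro-7-methoxycoumarin with the C5–C6 fused dimethyldihydropyran) | COc1cc2oc(=O)cc(Cl)c2c2c1CCC(C)(C)O2
F2 | step 5 | 4-(3-benzyloxyphenoxy) analogue of 6 | COc1cc2oc(=O)cc(Oc3cccc(OCc4ccccc4)c3)c2c2c1CCC(C)(C)O2
F3 | step 5 | ring-D O-benzyl ether of 12 | COc1cc2oc(=O)c3c4ccc(OCc5ccccc5)cc4oc3c2c2c1CCC(C)(C)O2
F4 | step 4 | 2-trimethylsilyloxy-4-ethoxycyclohexa-1,3-diene | CCOC1=CC(O[Si](C)(C)C)=CCC1
F5 | step 6 | 3'-bromo derivative of 11 (racemic; bromine on the CH between furan and ketone) | COc1cc2oc(=O)c3c4CCC(=O)C(Br)c4oc3c2c2c1CCC(C)(C)O2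
F6 | step 1 | 2,6-dihydroxy-4-methoxy-3-(3-methylbut-2-en-1-yl)acetophenone | CC(=O)c1c(O)cc(OC)c(CC=C(C)C)c1O
A1 | alternative 1 | phloroglucinol | Oc1cc(O)cc(O)c1
A2 | alternative 1 | ethyl 6-benzyloxy-2-oxo-2,3-dihydrobenzofuran-3-carboxylate (racemic) | CCOC(=O)C1C(=O)Oc2cc(OCc3ccccc3)ccc21
A3 | alternative 1 | 3-(4-benzyloxy-2-hydroxyphenyl)-4,5,7-trihydroxycoumarin | Oc1cc(O)c2c(O)c(-c3ccc(OCc4ccccc4)cc3O)c(=O)oc2c1
A4 | alternative 1 | 9-benzyloxy-1,3-dihydroxycoumestan | Oc1cc(O)c2c(c1)oc(=O)c1c3ccc(OCc4ccccc4)cc3oc12
A5 | alternative 2 | 8-[(4-benzyloxy-2-hydroxyphenyl)ethynyl]-5-methoxy-2,2-dimethylchroman-7-ol | COc1cc(O)c(C#Cc2ccc(OCc3ccccc3)cc2O)c2OC(C)(C)CCc12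
A6 | alternative 2 | ring-D O-benzyl ether of 12 | COc1cc2oc(=O)c3c4ccc(OCc5ccccc5)cc4oc3c2c2c1CCC(C)(C)O2
A7 | alternative 2 | isomeric coumestan with the lactone closed on ring D and the furan on ring A | O=c1oc2cc(OCc3ccccc3)ccc2c2oc3cc(OC)c4CCC(C)(C)Oc4c3c12
A8 | alternative 3 | 2,4-bis(benzyloxy)benzaldehyde | O=Cc1ccc(OCc2ccccc2)cc1OCc1ccccc1
A9 | alternative 3 | (E)-3-[2,4-bis(benzyloxy)phenyl]-1-(7-hydroxy-5-methoxy-2,2-dimethylchroman-8-yl)prop-2-en-1-one | COc1cc(O)c(C(=O)/C=C/c2ccc(OCc3ccccc3)cc2OCc2ccccc2)c2OC(C)(C)CCc12
A10 | alternative 3 | 3-[2,4-bis(benzyloxy)phenyl]-7-methoxychromen-4-one with the C5–C6 fused dimethyldihydropyran | COc1cc2occ(-c3ccc(OCc4ccccc4)cc3OCc3ccccc3)c(=O)c2c2c1CCC(C)(C)O2
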